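(The data were generated by integration with made-up constants.)

Late in the midnight run, at 10.0 h, left-handed substrate and right-handed substrate stood at 27.5% and 28.4%, level within the scatter, so I had to decide whether the next flask needed its full 15 h.

all flasks: left-handed substrate 0.025 M; right-handed substrate 0.025 M
- midnight: reagent 0.020 M; free catalyst 1.7 mM; run made earlier
- noon: reagent 0.020 M; free catalyst 2.6 mM; run made earlier
- flask: reagent 0.0200 M; free catalyst 1.2 mM; time 15 h

- midnight (time / h: left-handed substrate / %, right-handed substrate / %): 1.50: 32.8, 27.9; 3.00: 30.1, 28.9; 5.00: 27.9, 27.5; 6.00: 29.6, 30.7; 8.00: 30.2, 29.0; 10.0: 27.5, 28.4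
- noon (time / h: left-handed substrate / %, right-handed substrate / %): 0.667: 36.9, 26.8; 1.33: 33.1, 24.8; 2.00: 33.4, 23.9; 3.00: 29.7, 26.9; 5.00: 27.6, 28.8; 10.0: 30.1, 27.1

(each reading ± 1 percentage point)

- free catalyst is single-handed; left-handed substrate and right-handed substrate are mirror images of each other, charged as a racemate, each of them at the stated concentration
- the numbers in the tables scatter by 1 percentage point (one standard deviation)
- an excess is the difference of the two amounts in percent of their sum
- an excess is below zero if the other one leads

- part of the left-handed substrate and right-handed substrate charged together that has reacted at 15 h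
- excess of left-handed product over right-handed product in the product at 15 h
- excess of right-handed substrate over left-handed substrate among what is left of the two at 15 h

- I took the gap g, left-handed minus right-handed substrate, and its half-life h, the time in which g halves once reagent has stopped being used.
- The midnight run gave g = 4.9 percentage points at 1.50 h and 1.2 points at 3.00 h, so h = 0.739 h. With a scatter of 1 point on each reading, this was a rough reading.
- The midnight readings at 1.50 h put the substrates used at 39.3%, within the scatter of the 40.0% of them that the reagent can turn into product, for it is the limiting reagent.
- The flask is charged with 1.2 mM of free catalyst, so by my estimate equal catalyst × time puts that point at 2.12 h. That leaves 17.4 half-lives of h before 15 h.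
- I therefore committed to c, the part of the two substrates charged that has reacted, near 40.0%, and to eS, the excess of right-handed over left-handed substrate among what is left, at zero, and I kept the charge and took one sample at 15 h. The count gave me no number for eP, the excess of left-handed over right-handed product.
- The forecast stood at 41%, −37% and 0%: “The product therefore keeps its excess of right-handed”.
- The flask gave 41.4%, −49.8% and 0%, parting from the forecast on eP by 13 points.

    free catalyst + right-handed substrate ⇌ catalyst intermediate B (K = 140 M⁻¹, k = 67000 M⁻¹ h⁻¹)
    free catalyst ⇌ dormant form (K = 0.520, k = 0.280 h⁻¹)
    reagent + catalyst intermediate A → free catalyst + left-handed product (k = 2200 M⁻¹ h⁻¹)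
    reagent + free catalyst → spent catalyst (k = 5.00 M⁻¹ h⁻¹)
    reagent + catalyst intermediate B → free catalyst + right-handed product (k = 1100 M⁻¹ h⁻¹)
    free catalyst + left-handed substrate ⇌ catalyst intermediate A (K = 20.0 M⁻¹, k = 24000 M⁻¹ h⁻¹)
    left-handed substrate ⇌ right-handed substrate (k = 0.490 h⁻¹)

- In the flask, reagent stood at 0.0897% of its charge at 7.50 h, and 10.1 half-lives of h later eS was 0%. The product excess had already reached −49.6% at 1.50 h, while left-handed substrate still led at 36.7% to 29.9%. In the neighbour charged with 0.050 M of reagent, the count had not begun: reagent still stood at 2.33% of its charge at 15.0 h, c reached 97.4%, and left-handed substrate led right-handed at 1.38% to 1.27%, so eS was −4.08%.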